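All runs are calculated with made-up constants, and the scatter is random.

- south-east: solid monomer 20 mM; transfer agent 1 mM; initiator 1 mol%; run made earlier
- flask: solid monomer 20 mM; transfer agent 2.00 mM; initiator 1 mol%; time 40 min

- south-east (time / min: monomer in chains / %, solid monomer / %): 2.50: 9, 76; 5.00: 21, 61; 8.00: 34, 42; 10.0: 37, 36; 12.0: 39, 29

(scatter of a reading: 1.5 percentage points)

- as a solid, counted per litre of solution: solid monomer
- at the start none of the solid monomer is in solution
- no earlier run changes the charge of transfer agent; that part of a forecast is a guess

- red: doubling the amount of initiator, all else as stated
- violet: doubling the dissolution coefficient of the solid monomer, all else as stated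
- ochre: doubling the solubility of the solid monomer, all else as stated

* how much monomer in chains there is at 40 min, in percent of the solid monomer charged
* the change that raises the amount of monomer in chains at 40 min, in percent of the solid monomer charged most ("none" if none brings more than 2 percentage points) (red / violet / ochre / none)
* amount of monomer in chains at 40 min, in percent of the solid monomer charged, after red

1. Time first. In the south-east run I took dissolved monomer as what was neither solid nor in chains. The gain in chains per minute, per unit of that monomer, faded with a life of about 3.26 min, as a reading.

2. In that run the solid monomer shrank more slowly than growth faded, with a time of about 9.69 min.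

3. Both times are shorter than the 40 min asked. So I expected growth in the flask to end well before then, and I reckoned a tally, not a rate.

4. I followed one living end, assuming that each initiator starts one. At each fork it adds a monomer or stops. The last south-east reading gives 39.0 monomers per initiator charged, and that tally was still rising, so the chance of stopping at a fork was below 2.56%. Carrying the last gain per minute on for one life, I projected an end tally of 42.3 monomers per initiator, as a reading. I call this the chain length (kinetic chain length).

5. The flask holds 2.00 mM of transfer agent against 1 mM. If transfer agent caused no stops, my projected tally stayed at 42.3%; if it caused every stop, it fell to 21.1%. I committed to the middle, 31.7%. Counting one living end per initiator, red doubled that tally to 63.4%, so I chose red.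

6. The forecast differed: 43% (range 36% to 48%), 52% after red (range 44% to 62%), and violet as best, saying “I assume the transfer agent leaves the rate about unchanged, though that is a guess”.

7. The flask gave 31.5%, and 56.2% after red. The best change was red, with gains of 25 percentage points for red, 14 points for ochre and 5.9 points for violet.

    solid monomer ⇌ free monomer, rate k1*(cs1 - [free monomer]) while solid is left; crystals form when [free monomer] > cs1 (solubility = 7.20 mM, k = 0.00620 s⁻¹)
    living end + free monomer → dead end (k = 0.350 M⁻¹ s⁻¹)
    living end + transfer agent → dead chain (kL = 1.60 M⁻¹ s⁻¹)
    free monomer + living end → monomer in chains + living end, rate k4*[living end]*[free monomer] (k = 36.0 M⁻¹ s⁻¹)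
    initiator + monomer in chains → initiator + over-reaction product (k = 47.0 M⁻¹ s⁻¹)
    free monomer + initiator → living end + monomer in chains (k = 17.0 M⁻¹ s⁻¹)

The flask's chain length came to 31.5, shorter than the 42.3 I had projected for the south-east run, and that run itself reached 49.9% at 40 min. Its chains stayed short because living ends stopped on transfer agent: the run without that step reached 93.6% against 31.5%. A neighbour flask with 0.6 mol% of initiator and the same transfer agent gets 18.9% from this chain length; its computed result is 19.9%.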